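**Strategy.** The route rests on disconnecting C1–C2 of the cyclopentane (C1–C5) and tracing the C1–C2–C3 unit back to an enol ether C1–O–C3(=CH2). The precursor is a bridged ketal in which cycloheptane, cyclopropane, benzoxepine and both arenes already exist and an oxolane oxygen stands in for C2. The key step is an acid-catalysed Petasis–Ferrier-type 1,3 O→C rearrangement: ionisation at the ketal carbon C1 (the aryl-ether oxygen stays), then 5-(enolexo)-exo-trig aldol closure. It exploits the C1 tertiary aryl ether flanked by epimerisable C5 and C10: C1 is set by the tether from quaternary C4, and C5/C10 isomers are funnelled through the oxocarbenium/enol-ether equilibrium.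

Key step: step 12

Numbering used: aromadendrane numbering C1–C15 (C1 O-bearing carbon, C2/C3 cyclopentane CH2, C4 quaternary carbon with Me-15, C5 ring-fusion CH, C6/C7 cyclopropane CH, C8/C9 CH2, C10 CH with Me-14, C11 CMe2); C7′ = CH(Ph); aryl C1′ bears C7′, C2′ bears the ether oxygen, C6′ is the other ortho carbon.

Assumption: Rh/(S)-SEGPHOS is taken to deliver the (S)-lactone 11 by analogy with 1,4-additions to coumarins; if the sense is opposite, (R)-SEGPHOS is used.

Step 1
Reactants: 1 (+)-3-carene
Product: 2 keto acetal 1-[(1S,3R)-3-(2,2-dimethoxyethyl)-2,2-dimethylcyclopropyl]propan-2-one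
Conditions: O3, CH2Cl2/MeOH, −78 °C; then Me2S, TsOH (cat.), −78 → 23 °C
Reagents that add atoms: ozone ([O-][O+]=O); methanol (CO)
Why: Ozonolysis with reductive work-up cleaves the trisubstituted alkene and the aldehyde arm is acetalised selectively under acid catalysis, while both cyclopropane stereocentres (future C6 and C7) come unchanged from the chiral pool.

Step 2
Reactants: 2 keto acetal
Product: 3 enol silane {[3-[(1S,3R)-3-(2,2-dimethoxyethyl)-2,2-dimethylcyclopropyl]prop-1-en-2-yl]oxy}trimethylsilane
Conditions: LDA, TMSCl (in situ quench), THF, −78 °C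
Reagents that add atoms: chlorotrimethylsilane (C[Si](C)(C)Cl)
Why: Kinetic deprotonation of the methyl ketone at the methyl group and O-silylation give the terminal enol silane needed for a regiodefined Mukaiyama reaction.

Step 3
Reactants: 3 enol silane
Product: 5 enone (1S,7R)-8,8-dimethylbicyclo[5.1.0]oct-4-en-3-one, via β-methoxy ketone 4 (not isolated)
Conditions: TMSOTf (10 mol%), CH2Cl2, −78 °C; then DBU, 0 → 23 °C
Reagents that add atoms: none
Why: Intramolecular Mukaiyama aldol-type addition of the enol silane to the acetal-derived oxocarbenium ion closes the seven-membered ring (the cis-cyclopropane holds both arms on one side), and E1cB loss of methanol gives the conjugated enone.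

Step 4
Reactants: 5 enone
Product: 7 ketone (1S,7R)-4,8,8-trimethylbicyclo[5.1.0]octan-3-one (C10 epimers), via lithium enolate 6 (not isolated)
Conditions: L-Selectride, THF, −78 °C; then MeI, HMPA, −78 → 0 °C
Reagents that add atoms: iodomethane (CI)
Why: Conjugate reduction of the β-unsubstituted enone gives the C1/C10 enolate regiospecifically and C-methylation installs Me-14 (reductive enolate alkylation); the C10 configuration is left open because step 12 re-sets it.

Step 5
Reactants: 8 5,7-dihydroxycoumarin
Product: 9 5,7-bis(benzyloxy)coumarin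
Conditions: BnBr, K2CO3, DMF, 60 °C
Reagents that add atoms: benzyl bromide (BrCc1ccccc1)
Why: Williamson etherification protects both phenols as benzyl ethers, which should survive all later steps and are removed by hydrogenolysis at the end.

Step 6
Reactants: 9 5,7-bis(benzyloxy)coumarin; 10 phenylboronic acid
Product: 11 (S)-5,7-bis(benzyloxy)-4-phenylchroman-2-one
Conditions: [Rh(acac)(C2H4)2] (3 mol%), (S)-SEGPHOS, dioxane/H2O 10:1, 60 °C
Reagents that add atoms: none
Why: Rhodium-catalysed asymmetric 1,4-addition of the arylboronic acid to the coumarin (Hayashi–Miyaura reaction) sets C7′ under catalyst control, with the lactone holding the future ether oxygen on C3.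

Step 7
Reactants: 7 ketone; 11 (S)-lactone
Product: 14 keto lactone (4S)-5,7-bis(benzyloxy)-4-phenylchroman-2-one carrying at its C3 (= C4) the (1R,7R)-4,8,8-trimethyl-3-oxobicyclo[5.1.0]oct-2-yl group (new C4–C5 bond; C4/C10 epimers), via ketone lithium enolate 12 (not isolated), via lactone lithium enolate 13 (not isolated)
Conditions: LDA, THF, −78 °C (7 and 11 separately, 11 in excess); combine; Fe(acac)3, −78 → 0 °C
Reagents that add atoms: none
Why: Oxidative enolate heterocoupling, in which Fe(III) oxidises the more electron-rich lactone enolate to the C4 radical that adds to C5 of the kinetic ketone enolate; C4, C5 and C10 stay epimerisable here (C5 should settle with C4 anti to the cyclopropane) and are fixed in steps 9 and 12.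

Step 8
Reactants: 14 keto lactone
Product: 15 enol silane of 14 (C1=C10 isomer drawn)
Conditions: TMSOTf, Et3N, CH2Cl2, 0 °C
Reagents that add atoms: trimethylsilyl trifluoromethanesulfonate (C[Si](C)(C)OS(=O)(=O)C(F)(F)F)
Why: Soft enolisation silylates the ketone without a free enolate (which would attack the aryl lactone), masking C1 so that the lactone α-position is the only acidic site; either enol silane regioisomer serves.

Step 9
Reactants: 15 enol silane
Product: 17 C4-methylated lactone (Me-15 trans to phenyl on the lactone ring), via lithium lactone enolate 16 (not isolated)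
Conditions: LDA, THF/HMPA, −78 °C; then MeI, −78 → −40 °C
Reagents that add atoms: iodomethane (CI)
Why: Lactone enolate alkylation in which the pseudoaxial C7′ phenyl group (pushed axial by the peri benzyloxy group at C6′) blocks one face, so methyl enters anti to phenyl and sets the C4 quaternary centre with Me-15 trans and C5 cis to phenyl, as the target requires.

Step 10
Reactants: 17 C4-methylated lactone
Product: 19 bridged pseudo-ester (aryl ether oxygen and lactone oxygen both on C1), via enol lactone 18 (not isolated)
Conditions: CsF, MeCN, 23 °C; then MsOH (1.5 equiv), CH2Cl2, 4 Å MS, −20 → 0 °C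
Reagents that add atoms: none
Why: Fluoride frees the enolate, whose oxygen is acylated by the aryl lactone (5-exo-trig O→O acyl shift driven by release of the phenoxide; C-acylation would be 5-(enolendo)-exo-trig), and acid then adds the tethered phenol across the enol ester (kinetic pseudo-ester formation), closing the benzoxepine with C1 fixed because the oxygen can reach C1 only from the face of C7′.

Step 11
Reactants: 19 bridged pseudo-ester
Product: 20 bridged methylene ketal (C3=CH2 enol ether)
Conditions: Cp2TiMe2, toluene, 70 °C, dark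
Reagents that add atoms: dimethyltitanocene (C[Ti](C)(C1C=CC=C1)C1C=CC=C1)
Why: Petasis methylenation converts the acylal-type lactone carbonyl into the exocyclic enol ether (first stage of a Petasis–Ferrier sequence), adding C2 without touching a stereocentre.

Step 12
Reactants: 20 bridged methylene ketal
Product: 21 bridged ketone (3-oxo-di-O-benzyl-bis(deformyl)psiguadial A)
Conditions: CSA (0.2 equiv), 4 Å MS, ClCH2CH2Cl, 23 → 45 °C
Reagents that add atoms: none
Why: Acid ionises the ketal at C1 (C-protonation of the exocyclic enol ether, then heterolysis of the C1–O(oxolane) bond), leaving the O-aryl oxocarbenium ion inside the benzoxepine and the enol of the C3 methyl ketone, which recombine through carbon as C2 attacks C1. The closest known reaction types are the Petasis–Ferrier rearrangement and the aglycon-retaining Ferrier carbocyclisation, i.e. an intramolecular Mukaiyama-type aldol addition to an oxocarbenium ion. Only the cyclopentane (C1–C2–C3–C4–C5) is closed, by 5-(enolexo)-exo-trig attack, while the temporary oxolane opens to give the β-aryloxy ketone. C1 is controlled by the tether: C2 is delivered from C3 on quaternary C4, so the new C1–C2 bond must be cis to C4–C3 across the benzoxepine and the aryloxy group ends trans to C2. C5 and C10 are under Curtin–Hammett control because the oxocarbenium ion equilibrates with the aryl enol ethers (C1=C5, C1=C10), and closure should go through the ion with C4 anti to the cyclopropane at C5 and the C10 methyl anti to the incoming C2 (cis to oxygen). The step needs C–C bond formation to outrun hydrolysis and C2→C1 to win over C10→C3; dry conditions secure the first, and the second follows because closure from the isomeric fused chroman ketal would be 5-(enolendo)-exo-trig, so that ketal can only revert.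

Step 13
Reactants: 21 bridged ketone
Product: 23 di-O-benzyl-bis(deformyl)psiguadial A, via tosylhydrazone 22 (not isolated)
Conditions: TsNHNH2, EtOH, 70 °C; then catecholborane, CHCl3, 0 °C; NaOAc·3H2O, 60 °C
Reagents that add atoms: none
Why: Reductive deoxygenation through the tosylhydrazone (Caglioti-type reduction with catecholborane) turns C3=O into CH2 under near-neutral conditions that should avoid E1cB loss of the β-aryloxy group; no stereocentre is formed.

Step 14
Reactants: 23 di-O-benzyl-bis(deformyl)psiguadial A
Product: 24 bis(deformyl)psiguadial A (diphenol)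
Conditions: H2 (1 atm), Pd/C, EtOAc/MeOH, 23 °C
Reagents that add atoms: none
Why: Hydrogenolysis cleaves the two aryl benzyl ethers, while the cyclopropane, the tertiary alkyl aryl ether and the diarylmethine carry no benzylic C–O bond and should persist.

Step 15
Reactants: 24 diphenol
Product: 25 psiguadial A
Conditions: Cl2CHOMe, TiCl4, CH2Cl2, −78 → 0 °C; then H2O
Reagents that add atoms: dichloromethyl methyl ether (COC(Cl)Cl); water (O)
Why: Double Rieche formylation at the two free ring positions (each ortho/para to oxygen) and hydrolysis of the α-chloro ethers give the dialdehyde without touching a stereocentre.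

**Compound list**

1 | (+)-3-carene, (1S,6R)-3,7,7-trimethylbicyclo[4.1.0]hept-3-ene | CC1=CC[C@@H]2[C@H](C1)C2(C)C | starting material
2 | keto acetal 1-[(1S,3R)-3-(2,2-dimethoxyethyl)-2,2-dimethylcyclopropyl]propan-2-one | COC(OC)C[C@@H]1[C@H](CC(C)=O)C1(C)C | intermediate
3 | terminal TMS enol ether of 2 | COC(OC)C[C@@H]1[C@H](CC(=C)O[Si](C)(C)C)C1(C)C | intermediate
4 | β-methoxy ketone (1S,7R)-5-methoxy-8,8-dimethylbicyclo[5.1.0]octan-3-one (C5 epimers) | COC1C[C@@H]2[C@H](CC(=O)C1)C2(C)C | intermediate
5 | enone (1S,7R)-8,8-dimethylbicyclo[5.1.0]oct-4-en-3-one | O=C1C=CC[C@@H]2[C@H](C1)C2(C)C | intermediate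
6 | lithium (1S,7R)-8,8-dimethylbicyclo[5.1.0]oct-3-en-3-olate | [Li+].[O-]C1=CCC[C@@H]2[C@H](C1)C2(C)C | intermediate
7 | ketone (1S,7R)-4,8,8-trimethylbicyclo[5.1.0]octan-3-one (C10 epimers) | CC1CC[C@@H]2[C@H](CC1=O)C2(C)C | intermediate
8 | 5,7-dihydroxycoumarin | O=C1C=Cc2c(O)cc(O)cc2O1 | starting material
9 | 5,7-bis(benzyloxy)coumarin | O=C1C=Cc2c(OCc3ccccc3)cc(OCc3ccccc3)cc2O1 | intermediate
10 | phenylboronic acid | OB(O)c1ccccc1 | starting material
11 | (S)-5,7-bis(benzyloxy)-4-phenylchroman-2-one | O=C1C[C@@H](c2ccccc2)c2c(OCc3ccccc3)cc(OCc3ccccc3)cc2O1 | intermediate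
12 | kinetic lithium enolate of 7 (C1=C5 enolate) | [Li+].CC1CC[C@@H]2[C@H](C=C1[O-])C2(C)C | intermediate
13 | lithium enolate of lactone 11 | [Li+].[O-]C1=C[C@@H](c2ccccc2)c2c(OCc3ccccc3)cc(OCc3ccccc3)cc2O1 | intermediate
14 | keto lactone, C4–C5 linked (C7′ S; C5 with C4 anti to the cyclopropane; C4 and C10 epimers) | O=C1Oc2cc(OCc3ccccc3)cc(OCc3ccccc3)c2[C@H](c4ccccc4)C1[C@@H]5C(=O)C(C)CC[C@@H]6[C@H]5C6(C)C | intermediate
15 | TMS enol ether of 14 (C1=C10 isomer drawn) | O=C1Oc2cc(OCc3ccccc3)cc(OCc3ccccc3)c2[C@H](c4ccccc4)C1[C@@H]5C(O[Si](C)(C)C)=C(C)CC[C@@H]6[C@H]5C6(C)C | intermediate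
16 | lithium lactone enolate of 15 | [Li+].[O-]C1=C([C@@H]5C(O[Si](C)(C)C)=C(C)CC[C@@H]6[C@H]5C6(C)C)[C@@H](c4ccccc4)c2c(OCc3ccccc3)cc(OCc3ccccc3)cc2O1 | intermediate
17 | C4-methylated lactone enol silane (Me-15 trans to phenyl; C5 cis to phenyl) | O=C1Oc2cc(OCc3ccccc3)cc(OCc3ccccc3)c2[C@H](c4ccccc4)[C@]1(C)[C@@H]5C(O[Si](C)(C)C)=C(C)CC[C@@H]6[C@H]5C6(C)C | intermediate
18 | enol γ-lactone with free phenol (exocyclic C1=C10) | Oc1cc(OCc2ccccc2)cc(OCc2ccccc2)c1[C@H](c3ccccc3)[C@@]4(C)C(=O)OC5=C(C)CC[C@@H]6[C@H]([C@H]45)C6(C)C | intermediate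
19 | bridged pseudo-ester: 2-oxa analogue of 21 with C3 as lactone carbonyl (natural C10 epimer drawn; epimer mixture possible) | C[C@H]1CC[C@@H]2[C@H]([C@@H]3[C@]4(C)C(=O)O[C@@]31Oc1cc(OCc5ccccc5)cc(OCc5ccccc5)c1[C@@H]4c1ccccc1)C2(C)C | intermediate
20 | bridged methylene ketal (C3=CH2; natural C10 epimer drawn) | C[C@H]1CC[C@@H]2[C@H]([C@@H]3[C@]4(C)C(=C)O[C@@]31Oc1cc(OCc5ccccc5)cc(OCc5ccccc5)c1[C@@H]4c1ccccc1)C2(C)C | intermediate
21 | 3-oxo-di-O-benzyl-bis(deformyl)psiguadial A | C[C@H]1CC[C@@H]2[C@H]([C@@H]3[C@]4(C)C(=O)C[C@@]31Oc1cc(OCc5ccccc5)cc(OCc5ccccc5)c1[C@@H]4c1ccccc1)C2(C)C | intermediate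
22 | tosylhydrazone of 21 | C[C@H]1CC[C@@H]2[C@H]([C@@H]3[C@]4(C)C(=NNS(=O)(=O)c5ccc(C)cc5)C[C@@]31Oc1cc(OCc5ccccc5)cc(OCc5ccccc5)c1[C@@H]4c1ccccc1)C2(C)C | intermediate
23 | di-O-benzyl-bis(deformyl)psiguadial A | C[C@H]1CC[C@@H]2[C@H]([C@@H]3[C@]4(C)CC[C@@]31Oc1cc(OCc5ccccc5)cc(OCc5ccccc5)c1[C@@H]4c1ccccc1)C2(C)C | intermediate
24 | bis(deformyl)psiguadial A (diphenol) | C[C@H]1CC[C@@H]2[C@H]([C@@H]3[C@]4(C)CC[C@@]31Oc1cc(O)cc(O)c1[C@@H]4c1ccccc1)C2(C)C | intermediate
25 | psiguadial A | C[C@H]1CC[C@@H]2[C@H]([C@@H]3[C@]4(C)CC[C@@]31Oc1c(C=O)c(O)c(C=O)c(O)c1[C@@H]4c1ccccc1)C2(C)C | target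

**Step count.** Total: 15 steps. Longest linear sequence: 13 steps (steps 1–4, then 7–15).

**Three steps most likely to fail**

Step 7 (enolate heterocoupling). What may go wrong: homocoupling of either enolate, oxidation of the ketone enolate to an α-keto radical that opens the adjacent cyclopropane, or enolisation of the product ketone followed by acyl shift onto the aryl lactone. The fallback sets out from 7 and 11 and returns at 14. Lactone 11 is brominated at C3 (LiHMDS, then NBS, −78 °C) to the trans-3-bromo lactone F1, and ketone 7 is converted (LDA, TMSCl) into its kinetic enol silane F2. Visible-light photoredox alkylation (fac-Ir(ppy)3, 2,6-lutidine, MeCN, blue LEDs) then lets the C4 radical from F1 add to C5 of F2; oxidation and loss of silicon give 14 without any strong base.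

Step 10 (acyl shift and pseudo-ester formation). What may go wrong: under acid the acyl group migrates back to the phenol (re-forming the six-membered aryl lactone) or the enol ester hydrolyses faster than the phenol adds to it, so the bridged pseudo-ester does not accumulate. The fallback sets out from 17 and returns at 21. After CsF and a buffered quench the enol lactone 18 is isolated and methylenated (excess Cp2TiMe2, toluene, 70 °C) to the bis(enol ether) F3, which has no acyl group left to migrate. CSA in dichloroethane then adds the phenol to C1 and effects the same O→C rearrangement in one flask, the benzoxepine closing first and the cyclopentane last.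

Step 12 (key rearrangement). What may go wrong: under protic acid the ion pair recombines on oxygen and rests as the fused chroman ketal, the β-aryloxy ketone loses the aryloxy group by retro-oxa-Michael elimination, or C10 is not funnelled cleanly. The fallback sets out from 20 and returns at 23. Triisobutylaluminium (toluene, −78 → 0 °C) triggers the rearrangement through an aluminium enolate and reduces the ketone as it forms, giving the cyclopentanol F4 with the aryloxy group retained. Barton–McCombie deoxygenation follows: NaH, CS2, MeI give the xanthate F5, and Bu3SnH/AIBN (toluene, 80 °C) gives 23.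

**Further compounds**

F1 | step 7 | (3R,4S)-trans-5,7-bis(benzyloxy)-3-bromo-4-phenylchroman-2-one | O=C1Oc2cc(OCc3ccccc3)cc(OCc3ccccc3)c2[C@H](c4ccccc4)[C@H]1Br
F2 | step 7 | kinetic TMS enol ether of ketone 7 (C1=C5) | CC1CC[C@@H]2[C@H](C=C1O[Si](C)(C)C)C2(C)C
F3 | step 10 | bis(enol ether): 18 with the lactone C=O replaced by C=CH2 | Oc1cc(OCc2ccccc2)cc(OCc2ccccc2)c1[C@H](c3ccccc3)[C@@]4(C)C(=C)OC5=C(C)CC[C@@H]6[C@H]([C@H]45)C6(C)C
F4 | step 12 | 3-hydroxy-di-O-benzyl-bis(deformyl)psiguadial A (C3 carbinol configuration open) | C[C@H]1CC[C@@H]2[C@H]([C@@H]3[C@]4(C)C(O)C[C@@]31Oc1cc(OCc5ccccc5)cc(OCc5ccccc5)c1[C@@H]4c1ccccc1)C2(C)C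
F5 | step 12 | S-methyl xanthate of F4 | C[C@H]1CC[C@@H]2[C@H]([C@@H]3[C@]4(C)C(OC(=S)SC)C[C@@]31Oc1cc(OCc5ccccc5)cc(OCc5ccccc5)c1[C@@H]4c1ccccc1)C2(C)C
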